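The pitfall in repeating this run is to watch the crystals and read the flattening of links as a finished flask, yet links here count crystals too, so whatever leaves the solution stays in the count and the flattening has to be looked for elsewhere.

| setting | dusk | flask |
|---|---|---|
| first end groups | 0.50 M | 0.50 M |
| second end groups | 0.50 M | 0.500 M |
| remark | the very flask that is asked about, followed so far |  |
| time |  | 15 min |

dusk run (percent of the first end groups charged)

| time / min | links / % |
|---|---|
| 2.50 | 64.7 |
| 5.00 | 75.4 |
| 6.00 | 77.3 |
| 10.0 | 81.1 |

(standard deviation of a reading: 0.5 percentage points)

- amounts and yields of links count crystals too
- given per volume of solution although it is solid: crystals
- additions leave the volume as it is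
- the numbers in the tables scatter by 0.5 percentage points (one standard deviation)
- steps under discussion: first end groups + second end groups -> links; second end groups <-> dormant form; crystals <-> links

- zeta: at 15 min add first end groups, 50.0% of the amount charged, then wait 5.0 min
- beta: at 15 min add second end groups, 100% of the amount charged, then wait 5.0 min
- theta: change nothing and wait 5.0 min more

1. links, in percent of the first end groups first charged, at 15 min
2. the remedy with the largest gain of links, or "none" below 2 percentage points (zeta / beta / theta / none)
3. links present, in percent of the first end groups first charged, after zeta
4. links present, in percent of the first end groups first charged, after beta

We read the table from the top. The first row, 64.7% at 2.50 min, taken as plain pairing of equal charges, gives links over unlinked per minute of 0.733 min⁻¹, our pairing constant in fractions of the charge. The last two rows climb by 0.00950 min⁻¹, while first end groups stand between them at 20.8% of the charge, so the free second end groups come out near 6.23%, a rough reading since it rests on a difference of two readings that scatter by 0.5 percentage points each. That is less than the free first end groups, although the charges were equal, so second end groups are the limiting reagent, and their balance puts the missing 14.6% of their charge in the dormant form. What remains is 85.4%, the partner supply: the share of the first end groups that second end groups outside the dormant form can cover. We put links at 15 min between the last reading and this supply, near 83.3%, and we choose beta, since adding second end groups raises the supply and adding first end groups does not.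

The forecast gives 82.8% and names beta, with 84.8% after zeta and 98.8% after beta, on the ground of “second end groups slipping into the dormant form”; our links figure lies slightly above its own.

The flask gives 82.1%, and beta is the best remedy, gaining 17 points against 1.6 points for zeta and 0.81 points for theta, with 83.7% after zeta and 99.2% after beta.

    first end groups + second end groups → links (k = 0.0290 M⁻¹ s⁻¹)
    second end groups ⇌ dormant form (K = 8.80, k = 0.00160 s⁻¹)
    crystals ⇌ links, rate k3*(cs3 - [links]) while solid is left; crystals form when [links] > cs3 (solubility = 40.0 mM, k = 0.0310 s⁻¹)

With the step into the dormant form struck out both ways, this flask stands at 92.9% of links at 15 min instead of 82.1%, so that step accounts for 11 points, which is a part of the shortfall and not the whole of it. Beta lifts the partner supply of this flask from 85.4% to 185% of the first charge and links reach 99.2%, and the step into the dormant form is one part of that gain, which is 17 points with the step and 7 points with it struck out. In the neighbour flask charged with 0.12 M of second end groups, the supply scaled by the charges is 20.5%, and links there stand at 21.6%.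

(Readings and results were generated by integration from invented constants.)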